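I decided to read Wednesday's and Sunday's flasks off the midnight run instead of building a mechanism, and first I asked which given number had to be known well.

| flask | starting material | partner | free catalyst | remark | time |
|---|---|---|---|---|---|
| midnight | 0.020 M | 0.080 M | 1.4 mM | run made earlier |  |
| Wednesday's | 0.020 M | 0.0800 M | 1.7 mM |  | 1.0 h |
| Sunday's | 0.020 M | 0.0800 M | 2.0 mM |  | 1.0 h |

midnight run (percent of the starting material charged)

| time / min | starting material / % | target / % | catalyst intermediate A / % | isomer of the product / % |
|---|---|---|---|---|
| 4.00 | 88 | 10 | 3 | 0 |
| 12.0 | 68 | 25 | 2 | 7 |
| 20.0 | 52 | 30 | 1 | 13 |
| 30.0 | 39 | 37 | 0 | 23 |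
| 50.0 | 22 | 42 | 0 | 36 |
| 60.0 | 13 | 40 | 0 | 39 |

(each reading ± 2 percentage points)

- what was read earlier has a scatter of 2 percentage points, one standard deviation
- no earlier run changes the charge of free catalyst; that part of a forecast is a guess

1. which of these there is most of at the end, counted by the starting material in it, Wednesday's (target / catalyst intermediate A / starting material / isomer of the product)
2. which of these there is most of at the end, counted by the starting material in it, Sunday's (target / catalyst intermediate A / starting material / isomer of the product)
3. the largest of these amounts at the end, in percent of the starting material charged, Wednesday's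
4. the largest of these amounts at the end, in percent of the starting material charged, Sunday's

The charges of starting material and partner stand as at midnight, 0.020 M and 0.0800 M, so they carried no error into the comparison, and the time of 1.0 h equals midnight's last reading at 60.0 min. Leaving the catalyst charge out of the reckoning, I had both flasks at that reading, isomer 39% against target 40%, level within the scatter of 2 percentage points. That left the catalyst charge, which no earlier run varies. Assuming proportion, I reckoned 72.9 min for Wednesday's and 85.7 min for Sunday's as the midnight-equivalent time, the flask's time multiplied by its catalyst charge as a fraction of the midnight charge, which is a normalised time axis. Midnight's isomer gained 16 points over its last 30.0 min, and that slope carried on gave me 45.9% and 52.7%. So the catalyst guess was worth 6.9 points and 14 points, more than the scatter. Sunday's reckoned gain is more than the 13% of starting material read at midnight's end, so I held that figure as high. Taking the target to stay near its last reading, I named the isomer for both flasks.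

The forecast also named isomer of the product for Wednesday's and isomer of the product for Sunday's, at 48% and 54%, a little above my figures, with the first step “assumed proportional to catalyst”.

The simulation gave the isomer as the largest in both flasks: at its 72.9 min of midnight-equivalent time Wednesday's flask held 47.3% against target 41.3%, and Sunday's flask held 50.7% against 41.8%.

    catalyst intermediate C → free catalyst + target (k = 1.40 s⁻¹)
    catalyst intermediate A → catalyst intermediate B (k = 0.0170 s⁻¹)
    starting material + free catalyst ⇌ catalyst intermediate A (K = 370 L mol⁻¹, k = 0.670 L mol⁻¹ s⁻¹)
    target + free catalyst ⇌ isomer of the product + free catalyst, rate k4*[free catalyst]*[target] forward; the back reaction follows from the equilibrium constant (K = 1.30, k = 0.960 L mol⁻¹ s⁻¹)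
    starting material + catalyst intermediate C → spent catalyst B (k = 0.0320 L mol⁻¹ s⁻¹)
    partner + catalyst intermediate B ⇌ catalyst intermediate C (K = 4.00 L mol⁻¹, k = 20.0 L mol⁻¹ s⁻¹)
    catalyst intermediate A → spent catalyst A (k = 4.00 × 10⁻⁴ s⁻¹)

Wednesday's isomer stands there because of the back run from isomer to target: the same run without that step reaches 77.1% instead of 47.3%. The neighbour of Sunday's flask, charged with 0.500 mM of free catalyst, has 21.4 min of midnight-equivalent time; midnight read isomer 13% at 20.0 min, and that neighbour ended at 11.8%.

The earlier runs and the new flask were computed with constants of no real substance; noise was put on by code.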